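69.9 % in summer and 70.0 % in winter: that is how much of the starting material spared by the protic impurity stood as target after 120 s. The two runs carry different impurity, yet these numbers differ by 0.100 percentage points, with a scatter of 0.5 points on each reading.

| flask | starting material | second substrate | protic impurity | free catalyst | remark | time |
|---|---|---|---|---|---|---|
| summer | 0.89 M | 0.445 M | 0.050 M | 180 mM | run made earlier |  |
| winter | 0.89 M | 0.445 M | 0.084 M | 180 mM | run made earlier |  |
| theta | 0.89 M | 0.445 M | 0.0400 M | 180 mM |  | 2.5 min |
| eta | 0.89 M | 0.445 M | 0.0800 M | 180 mM |  | 2.5 min |
| epsilon | 0.89 M | 0.445 M | 0.200 M | 180 mM |  | 2.5 min |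

| run | time / s | target / % | starting material / % |
|---|---|---|---|
| summer | 10.0 | 4.0 | 84.0 |
| summer | 25.0 | 13.3 | 72.4 |
| summer | 50.0 | 29.5 | 57.2 |
| summer | 80.0 | 47.6 | 40.8 |
| summer | 120 | 66.0 | 23.8 |
| winter | 20.0 | 10.7 | 73.4 |
| winter | 40.0 | 22.5 | 60.0 |
| winter | 60.0 | 35.4 | 48.1 |
| winter | 80.0 | 46.0 | 38.8 |
| winter | 120 | 63.4 | 22.9 |

(readings scatter by 0.5 percentage points)

- steps that have been proposed: second substrate + free catalyst <-> catalyst intermediate B; starting material + protic impurity -> quenched substrate; catalyst intermediate A -> free catalyst + target; catalyst intermediate B -> free catalyst + second product; starting material + free catalyst <-> catalyst intermediate A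
- "hardly changes" means that all values lie within two and a half points (for a concentration: within two and a half percent of the largest)

* amount of target at the end, in percent of the starting material charged for theta, eta, epsilon, in this order
* how the row runs (hardly changes / falls, then rises / rises, then falls / falls all the way / rises all the way)

What does the impurity do to the charge?
It turns starting material into quenched substrate, one for one, and its charge is smaller, so it is the limiting reagent of that step. The spared fraction is then one minus impurity charge over starting material charge: 94.4 % in summer, 90.6 % in winter.

Can you read that from the runs?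
Add target and starting material and see what is missing. At 120 s winter misses 3.5 points more than summer, and the charges differ by 3.8 points.

Perhaps the impurity is still working then?
At 80.0 s that difference already reads 3.6 points, so I take the quench as finished by then.

The asked time lies beyond every reading. What now?
I freeze one quantity, the converted share, target over spared fraction. Averaged over both runs it reads 50.6 % at 80.0 s and 70.0 % at 120 s. Read from these two averages and taken as steady, the unconverted part shrinks at 0.0124 s⁻¹. Carried on to 2.5 min, the converted share becomes 79.3 %.

Your row?
Share times spared fraction: 75.8 %, 72.2 %, 61.5 %, falling all the way.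

Where is it weakest?
At epsilon: the runs tested the share up to 0.084 M, and epsilon holds 0.200 M.

The forecast gives 78 %, 74.7 % and 64.5 %, falls all the way, above my row at each point, and it too holds that “the impurity destroys starting material roughly one-for-one”.

The flask gives 75.7 %, 72.7 % and 63.4 %, falls all the way.

    second substrate + free catalyst ⇌ catalyst intermediate B (K = 19.0 M⁻¹, k = 0.350 M⁻¹ s⁻¹)
    starting material + protic impurity → quenched substrate (k = 0.840 M⁻¹ s⁻¹)
    catalyst intermediate A → free catalyst + target (k = 0.0810 s⁻¹)
    catalyst intermediate B → free catalyst + second product (k = 0.650 s⁻¹)
    starting material + free catalyst ⇌ catalyst intermediate A (K = 65.0 M⁻¹, k = 0.100 M⁻¹ s⁻¹)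

In epsilon, quenched substrate stands at 22.5 % of the starting material charged at 1.25 min and at 22.5 % at 2.50 min. The converted share comes to 79.3 % in theta, against 79.3 % carried, and to 81.8 % in epsilon. Take the quench step out of epsilon and the spared fraction is whole, so the carried share is itself the target, 79.3 %; that flask gives 78.7 %.

The readings were computed on assumed constants; scatter was added.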